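**Retrosynthetic overview**
1. Feature: in ring B (C5–C10) the unit C7(=O)–C8–C9(–O) is an aldol retron. Its aldol oxygen is the ether oxygen of ring C (O/C9/C11/C12/C13), so C9 can react as a cyclic oxocarbenium carbon already bonded to quaternary C10 (labdane numbering).
2. Late stage: the 6β-acetate and the ring D enol ether go back to a 7-oxo-9α,13-epoxide with ring D as a γ-lactone. The C6 oxygen comes from Δ6 silyl enol ether hydroboration, a 6-ketone and α-face hydride; ring D comes from lactol dehydration.
3. Key disconnection C8–C9: ring B opens to a seco-drimane ethyl ketone, activated as its C7 silyl enol ether, that carries ring C as a 4,5-dihydrofuran.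
4. Ring C comes from 5-endo-dig closure of a C9≡C11 alkynol. C12–C13 comes from a propargylic bromide and the (R)-malic acid dioxolanone, which sets C13. Ring A with C5 and C10 comes from sclareolide by excision of C8/C17 (Δ8-en-7-one ozonolysis) and rebuilding of the ethyl ketone.
5. Ring order: A (kept from sclareolide), D (as lactone), C, B, then D adjusted to the dihydrofuran.

Key step: step 15

Assumption: the C15 lactol carbon and its derivatives are carried as anomeric mixtures, which has no consequence because C15 becomes sp2 when ring D is dehydrated.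

**Step 1**
Reactants: 1 (+)-sclareolide
Product: 2 methyl 13,14,15,16-tetranorlabd-8-en-12-oate (Δ8(9) ester; 5α-H and 10β-Me as in 1)
Conditions: conc. H2SO4 (cat.), MeOH, reflux
Reagents that add atoms: methanol, CO
Why: Acid-catalysed methanolysis of the lactone and E1 loss of the tertiary C8 oxygen under equilibrating conditions should funnel the alkene isomers to the tetrasubstituted Δ8(9) ester while C5 and C10 stay untouched.

**Step 2**
Reactants: 2 Δ8(9) ester
Product: 3 methyl 7-oxo-13,14,15,16-tetranorlabd-8-en-12-oate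
Conditions: CrO3, 3,5-dimethylpyrazole, CH2Cl2, −20 °C
Reagents that add atoms: chromium trioxide, O=[Cr](=O)=O
Why: Allylic oxidation with the CrO3–dimethylpyrazole complex should take the ring methylene C7, whose axial C–H bond is aligned with the alkene, in preference to the C17 methyl group and the more crowded C11 methylene, and give the conjugated enone.

**Step 3**
Reactants: 3 enone ester
Product: 4 2-[(1S,2S)-2-(3-methoxy-3-oxopropanoyl)-2,6,6-trimethylcyclohexyl]acetic acid (8,9-seco compound; C7 acid and C9 β-keto ester)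
Conditions: O3, CH2Cl2–MeOH, −78 °C; then 30 % H2O2, AcOH, rt
Reagents that add atoms: ozone, [O-][O+]=O; hydrogen peroxide, OO
Why: Ozonolysis of the C8=C9 bond, then peroxide cleavage of the resulting C7–C8 α-dicarbonyl unit (the usual enone to keto acid degradation with loss of the α-carbon), excises C8 and C17 and leaves C9 as a ketone on quaternary C10.

**Step 4**
Reactants: 4 seco keto acid
Product: 6 C7 N-methoxy-N-methylamide of the seco keto ester, via acyl imidazole 5 (not isolated)
Conditions: 1,1'-carbonyldiimidazole, CH2Cl2, 0 °C; then MeNH(OMe)·HCl, rt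
Reagents that add atoms: N,O-dimethylhydroxylamine hydrochloride, CNOC.Cl
Why: Acyl imidazole activation and aminolysis (Weinreb amide formation) run near neutrality and leave the β-keto ester alone, and any enol lactone formed from the δ-keto acid is opened by the same amine to the same amide.

**Step 5**
Reactants: 6 Weinreb amide
Product: 7 methyl 3-oxo-3-[(1S,2S)-1,3,3-trimethyl-2-(2-oxobutyl)cyclohexyl]propanoate (C7 ethyl ketone)
Conditions: EtMgBr (2.3 equiv), THF, −20 to 0 °C; aq. NH4Cl
Reagents that add atoms: ethylmagnesium bromide, CC[Mg]Br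
Why: In this Weinreb ketone synthesis the first equivalent of Grignard reagent turns the β-keto ester into an unreactive magnesium enolate, and the second adds to the amide to give a chelate that releases the ethyl ketone (new C8 and C17) only on work-up.

**Step 6**
Reactants: 7 ethyl ketone β-keto ester
Product: 8 C7 ethylene ketal of 7
Conditions: (Me3SiOCH2)2, TMSOTf (5 mol %), CH2Cl2, −78 to −20 °C; pyridine quench
Reagents that add atoms: 1,2-bis(trimethylsilyloxy)ethane, C[Si](C)(C)OCCO[Si](C)(C)C
Why: Noyori ketalisation at low temperature takes the unhindered C7 ketone, leaves the neopentyl and partly enolised C9 carbonyl, and is mild enough to avoid a Knoevenagel-type closure from C11 to C7 in this 1,5-dicarbonyl compound.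

**Step 7**
Reactants: 8 ketal β-keto ester
Product: 10 methyl 3-{(1S,2S)-2-[(2-ethyl-1,3-dioxolan-2-yl)methyl]-1,3,3-trimethylcyclohexyl}prop-2-ynoate, via Z enol triflate 9 (not isolated)
Conditions: LiN(SiMe3)2 (1.1 equiv), Et2O, −78 °C; Tf2O; then LiN(SiMe3)2 (2 equiv), −78 °C to rt
Reagents that add atoms: none
Why: O-triflation of the chelated lithium enolate gives the Z enol triflate with H11 anti to the triflate, and base-induced elimination (the known one-pot β-keto ester to 2-alkynoate conversion) can only give the alkyne because C10 has no hydrogen for allene formation.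

**Step 8**
Reactants: 10 alkynoate
Product: 11 propargylic alcohol (C9≡C11–C12H2OH; C7 ketal)
Conditions: i-Bu2AlH (2.5 equiv), CH2Cl2, −78 °C; aq. potassium sodium tartrate
Reagents that add atoms: none
Why: 1,2-Reduction of the alkynoate with i-Bu2AlH at low temperature gives the primary propargylic alcohol without hydroalumination of the alkyne or opening of the dioxolane.

**Step 9**
Reactants: 11 propargylic alcohol
Product: 12 propargylic bromide (C9≡C11–C12H2Br; C7 ketal)
Conditions: CBr4, PPh3, 2,6-lutidine, CH2Cl2, 0 °C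
Reagents that add atoms: carbon tetrabromide, BrC(Br)(Br)Br
Why: The Appel reaction converts the unhindered primary alcohol into the bromide under nearly neutral conditions that the ketal tolerates.

**Step 10**
Reactants: 13 (R)-malic acid
Product: 14 (2R,4R)-2-tert-butyl-5-oxo-1,3-dioxolane-4-acetic acid (cis)
Conditions: pivalaldehyde, p-TsOH (cat.), pentane, reflux (Dean–Stark); recrystallisation
Reagents that add atoms: pivalaldehyde, CC(C)(C)C=O
Why: Acid-catalysed acetalisation of the α-hydroxy acid unit with removal of water gives the five-membered dioxolanone, whose favoured cis isomer is purified by crystallisation and stores the stereochemical information at the acetal carbon.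

**Step 11**
Reactants: 14 cis dioxolanone acid; 12 propargylic bromide
Product: 16 (2R,4R)-4-alkylated dioxolanone acid with C12 bonded to C13 (13R; C12 trans to tert-butyl), via dilithium enolate 15 (not isolated)
Conditions: 14 (1.5 equiv), LiN(SiMe3)2 (3.1 equiv), THF, −78 °C; then 12, −78 to −20 °C; cold 0.5 M HCl
Reagents that add atoms: none
Why: In this alkylation by self-regeneration of stereocentres the reactive, unhindered propargylic bromide attacks the enolate on the face anti to the tert-butyl group, so C12 takes the place of the former hydrogen with retention and C13 is set as R.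

**Step 12**
Reactants: 16 alkylated dioxolanone acid
Product: 18 (4R)-4-hydroxy-4-{3-[(1S,2S)-1,3,3-trimethyl-2-(2-oxobutyl)cyclohexyl]prop-2-yn-1-yl}oxolan-2-one, via dihydroxy acid 17 (not isolated)
Conditions: NaH (1.05 equiv), THF, 0 °C; LiBH4 (3 equiv), 0 °C to rt; then 2 M HCl, THF, rt
Reagents that add atoms: water, O
Why: Borohydride reduces the activated acylal-type carbonyl C16 to the primary alcohol while the C15 carboxylate is inert, and the acid work-up lactonises O16 onto C15 (ring D) and hydrolyses the dioxolane without touching C13.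

**Step 13**
Reactants: 18 alkynol keto lactone
Product: 19 seco-drimane ethyl ketone with ring C as 4,5-dihydrofuran spiro-fused to the ring D lactone (5S,10S,13R)
Conditions: Ph3PAuNTf2 (3 mol %), 2,6-di-tert-butylpyridine (6 mol %), 4 Å MS, toluene, rt; Et3N quench, Et3N-deactivated silica
Reagents that add atoms: none
Why: In this monovalent-gold cycloisomerisation of a homopropargylic alcohol the C13 hydroxyl attacks the activated alkyne at C9 in the 5-endo-dig mode (the 4-exo mode is strained), protodeauration gives the enol ether, and the hindered base keeps the medium from turning acidic.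

**Step 14**
Reactants: 19 dihydrofuran ethyl ketone
Product: 20 (Z)-C7 tert-butyldimethylsilyl enol ether of 19 (C7=C8)
Conditions: TBSOTf (1.2 equiv), Et3N (3 equiv), CH2Cl2, −78 to 0 °C; aq. NaHCO3
Reagents that add atoms: tert-butyldimethylsilyl triflate, CC(C)(C)[Si](C)(C)OS(=O)(=O)C(F)(F)F
Why: Soft enolisation silylates the ketone faster than the lactone, avoids a lactone enolate that would expel the C13 oxygen, removes a proton from the open C8 methylene and not from C6 next to crowded C5, and gives mainly the Z enol ether as is usual for ethyl ketones.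

**Step 15**
Reactants: 20 silyl enol ether dihydrofuran
Product: 22 (13R)-9α,13-epoxy-7-oxolabdan-15,16-olide (8α-Me), via C9 oxocarbenium triflimide 21 (not isolated)
Conditions: Tf2NH (1.05 equiv), CH2Cl2 (0.01 M), −78 °C; sat. aq. NaHCO3 at −78 °C
Reagents that add atoms: none
Why: Tf2NH protonates the more basic alkyl enol ether of ring C at C11 to give the five-membered C9 oxocarbenium ion 21, C8 of the silyl enol ether adds to C9, and transfer of the silyl group to the triflimide anion releases the C7 ketone. The closest known reaction type is the intramolecular Mukaiyama aldol addition of a silyl enol ether to a cyclic oxocarbenium ion. Ring B closes in the 6-(enolendo)-exo-trig mode through a chair in which the C5–C6 and C10–C9 bonds are the two equatorial arms of ring A, so the trans ring fusion follows from the preset C5 and C10. C9 should be set by this chair, which places the small ring oxygen in the axial α site anti to the C10 methyl group and the larger C11 methylene in the equatorial β site, and this is also the more stable arrangement. C8 is set by the Z geometry of the enol ether, whose methyl group lies trans to C6 and so ends equatorial (α), the epimer that any later enolisation also favours because an axial methyl would meet the C10 methyl group. The step needs the closure C8-to-C9 to win over the reverse closure C11-to-C7, which the free ketone 19 would invite by offering an acid-activated carbonyl to the nucleophilic C11: in 20 C7 is masked as the less basic, bulkier silyl enol ether, C6 cannot reach C9 (four-membered ring), and the low temperature and non-basic anion hold back loss of the C13–O or C9–O bond.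

**Step 16**
Reactants: 22 7-oxo lactone
Product: 23 Δ6 tert-butyldimethylsilyl enol ether of 22 (C6=C7)
Conditions: TBSOTf (1.3 equiv), Et3N (4 equiv), CH2Cl2, 0 °C; aq. NaHCO3
Reagents that add atoms: tert-butyldimethylsilyl triflate, CC(C)(C)[Si](C)(C)OS(=O)(=O)C(F)(F)F
Why: Soft enolisation again spares the β-alkoxy lactone, and the enol ether should form toward C6 because the Δ7 isomer would be tetrasubstituted and would press C17 against C11 and the silyloxy group.

**Step 17**
Reactants: 23 Δ6 silyl enol ether
Product: 25 6α-hydroxy-7β-(tert-butyldimethylsilyloxy) lactone, via C6 alkylborane 24 (not isolated)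
Conditions: BH3·THF (2 equiv), THF, 0 °C to rt; then NaBO3·4H2O, THF–H2O, rt
Reagents that add atoms: sodium perborate tetrahydrate, [Na+].[O-]OB=O.O.O.O.O
Why: Hydroboration–oxidation of a silyl enol ether places boron on C6, β to oxygen, and syn addition on the α face (the β face is closed by the axial C4 and C10 methyl groups) gives the trans-diequatorial 6α-ol 7β-silyl ether, whose rigid B/O pair cannot reach an elimination geometry, while the lactone is reduced far more slowly.

**Step 18**
Reactants: 25 6α-alcohol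
Product: 26 6-oxo-7β-(tert-butyldimethylsilyloxy) lactone
Conditions: Dess–Martin periodinane, NaHCO3, CH2Cl2, 0 °C to rt
Reagents that add atoms: none
Why: Buffered Dess–Martin oxidation converts the equatorial alcohol into the ketone without epimerising C5 or C7 and without touching lactone or silyl ether.

**Step 19**
Reactants: 26 6-ketone lactone
Product: 27 6β-hydroxy-7β-(tert-butyldimethylsilyloxy) C15 lactol
Conditions: i-Bu2AlH (3.5 equiv), CH2Cl2, −78 °C; aq. potassium sodium tartrate
Reagents that add atoms: none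
Why: Hydride can reach the C6 ketone only from the α face because the axial C4 and C10 methyl groups close the β face, which gives the axial 6β-alcohol, and the same reagent stops the lactone at the aluminium hemiacetal and hence at the lactol.

**Step 20**
Reactants: 27 lactol
Product: 29 6β-hydroxy-7β-(tert-butyldimethylsilyloxy)-9α,13;15,16-diepoxylabd-14-ene (13R), via C15 mesylate 28 (not isolated)
Conditions: MsCl (1.3 equiv), Et3N (6 equiv), CH2Cl2, −40 °C to rt
Reagents that add atoms: none
Why: In this lactol dehydration the reactive anomeric hydroxyl is mesylated and loses methanesulfonate with H14 under excess amine to give the C14=C15 enol ether (C13 has no hydrogen), while the 6β-hydroxyl between two syn-axial methyl groups and the silyl ether is too hindered to react.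

**Step 21**
Reactants: 29 6β-alcohol
Product: 30 6β-acetoxy-7β-(tert-butyldimethylsilyloxy)-9α,13;15,16-diepoxylabd-14-ene
Conditions: Ac2O (excess), DMAP, Et3N, CH2Cl2, 40 °C
Reagents that add atoms: acetic anhydride, CC(=O)OC(C)=O
Why: DMAP-catalysed acylation with excess anhydride and gentle heating is the standard answer to hindered axial alcohols, and the basic medium is safe for the acid-labile ring D.

**Step 22**
Reactants: 30 acetate silyl ether
Product: 31 6β-acetoxy-7β-hydroxy-9α,13;15,16-diepoxylabd-14-ene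
Conditions: n-Bu4NF–AcOH (1:1, 3 equiv), THF, 0 °C to rt
Reagents that add atoms: none
Why: Fluoride cleaves the silyl ether, and the acetic acid buffer protonates the C7 alkoxide as it forms, which suppresses acetyl migration from O6 and keeps the medium too weakly acidic to open ring D.

**Step 23**
Reactants: 31 7β-alcohol
Product: 32 (13R)-6β-acetoxy-9α,13;15,16-diepoxylabd-14-en-7-one (target)
Conditions: Dess–Martin periodinane, NaHCO3 (excess), CH2Cl2, 0 °C
Reagents that add atoms: none
Why: Dess–Martin oxidation buffered with solid NaHCO3 restores the C7 ketone under neutral conditions that should leave the enol ether, the axial C6 acetate and the equatorial C8 methyl group unchanged.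

**Compound list**
1 | (+)-sclareolide | C1C[C@@]2(C)OC(=O)C[C@@H]2[C@@]3(C)CCCC(C)(C)[C@H]13 | starting material
2 | methyl 13,14,15,16-tetranorlabd-8-en-12-oate | COC(=O)CC1=C(C)CC[C@H]2C(C)(C)CCC[C@]12C | intermediate
3 | methyl 7-oxo-13,14,15,16-tetranorlabd-8-en-12-oate | COC(=O)CC1=C(C)C(=O)C[C@H]2C(C)(C)CCC[C@]12C | intermediate
4 | 8,9-seco keto acid (C7 acid, C9 β-keto ester) | OC(=O)C[C@H]1C(C)(C)CCC[C@]1(C)C(=O)CC(=O)OC | intermediate
5 | C7 acyl imidazole of 4 | O=C(C[C@H]1C(C)(C)CCC[C@]1(C)C(=O)CC(=O)OC)n1ccnc1 | intermediate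
6 | C7 Weinreb amide | CON(C)C(=O)C[C@H]1C(C)(C)CCC[C@]1(C)C(=O)CC(=O)OC | intermediate
7 | seco ethyl ketone β-keto ester | CCC(=O)C[C@H]1C(C)(C)CCC[C@]1(C)C(=O)CC(=O)OC | intermediate
8 | C7 ethylene ketal of 7 | CCC1(OCCO1)C[C@H]2C(C)(C)CCC[C@]2(C)C(=O)CC(=O)OC | intermediate
9 | (Z)-C9 enol triflate | CCC1(OCCO1)C[C@H]2C(C)(C)CCC[C@]2(C)/C(OS(=O)(=O)C(F)(F)F)=C/C(=O)OC | intermediate
10 | C9≡C11 alkynoate | CCC1(OCCO1)C[C@H]2C(C)(C)CCC[C@]2(C)C#CC(=O)OC | intermediate
11 | propargylic alcohol | CCC1(OCCO1)C[C@H]2C(C)(C)CCC[C@]2(C)C#CCO | intermediate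
12 | propargylic bromide | CCC1(OCCO1)C[C@H]2C(C)(C)CCC[C@]2(C)C#CCBr | intermediate
13 | (R)-malic acid | O[C@H](CC(=O)O)C(=O)O | starting material
14 | (2R,4R)-2-tert-butyl-5-oxo-1,3-dioxolane-4-acetic acid | OC(=O)C[C@H]1O[C@@H](C(C)(C)C)OC1=O | intermediate
15 | dilithium enolate carboxylate of 14 | [Li+].[Li+].[O-]C(=O)CC1=C([O-])O[C@H](C(C)(C)C)O1 | intermediate
16 | C13-alkylated dioxolanone acid (13R) | CCC1(OCCO1)C[C@H]2C(C)(C)CCC[C@]2(C)C#CC[C@]3(CC(=O)O)O[C@@H](C(C)(C)C)OC3=O | intermediate
17 | (13R)-13,16-dihydroxy C15 acid, C7 ketal | CCC1(OCCO1)C[C@H]2C(C)(C)CCC[C@]2(C)C#CC[C@](O)(CO)CC(=O)O | intermediate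
18 | alkynol keto lactone | CCC(=O)C[C@H]1C(C)(C)CCC[C@]1(C)C#CC[C@@]2(O)CC(=O)OC2 | intermediate
19 | seco-drimane ethyl ketone with spiro dihydrofuran lactone | CCC(=O)C[C@H]1C(C)(C)CCC[C@]1(C)C3=CC[C@]2(CC(=O)OC2)O3 | intermediate
20 | (Z)-C7 TBS enol ether of 19 | C/C=C(\O[Si](C)(C)C(C)(C)C)C[C@H]1C(C)(C)CCC[C@]1(C)C3=CC[C@]2(CC(=O)OC2)O3 | intermediate
21 | C9 oxocarbenium triflimide | C/C=C(\O[Si](C)(C)C(C)(C)C)C[C@H]1C(C)(C)CCC[C@]1(C)C3=[O+][C@@]2(CC(=O)OC2)CC3.[N-](S(=O)(=O)C(F)(F)F)S(=O)(=O)C(F)(F)F | intermediate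
22 | (13R)-9α,13-epoxy-7-oxolabdan-15,16-olide | C1C(=O)[C@@H](C)[C@]2(CC[C@]3(CC(=O)OC3)O2)[C@@]2(C)CCCC(C)(C)[C@H]12 | intermediate
23 | Δ6 TBS enol ether of 22 | C1=C(O[Si](C)(C)C(C)(C)C)[C@@H](C)[C@]2(CC[C@]3(CC(=O)OC3)O2)[C@@]2(C)CCCC(C)(C)[C@H]12 | intermediate
24 | C6α alkylborane | B[C@H]1[C@H](O[Si](C)(C)C(C)(C)C)[C@@H](C)[C@]2(CC[C@]3(CC(=O)OC3)O2)[C@@]2(C)CCCC(C)(C)[C@H]12 | intermediate
25 | 6α-hydroxy-7β-TBSO lactone | O[C@H]1[C@H](O[Si](C)(C)C(C)(C)C)[C@@H](C)[C@]2(CC[C@]3(CC(=O)OC3)O2)[C@@]2(C)CCCC(C)(C)[C@H]12 | intermediate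
26 | 6-oxo-7β-TBSO lactone | O=C1[C@H](O[Si](C)(C)C(C)(C)C)[C@@H](C)[C@]2(CC[C@]3(CC(=O)OC3)O2)[C@@]2(C)CCCC(C)(C)[C@H]12 | intermediate
27 | 6β-hydroxy-7β-TBSO C15 lactol | O[C@@H]1[C@H](O[Si](C)(C)C(C)(C)C)[C@@H](C)[C@]2(CC[C@]3(CC(O)OC3)O2)[C@@]2(C)CCCC(C)(C)[C@H]12 | intermediate
28 | C15 mesylate of 27 | O[C@@H]1[C@H](O[Si](C)(C)C(C)(C)C)[C@@H](C)[C@]2(CC[C@]3(CC(OS(C)(=O)=O)OC3)O2)[C@@]2(C)CCCC(C)(C)[C@H]12 | intermediate
29 | 6β-hydroxy-7β-TBSO-9α,13;15,16-diepoxylabd-14-ene | O[C@@H]1[C@H](O[Si](C)(C)C(C)(C)C)[C@@H](C)[C@]2(CC[C@]3(C=COC3)O2)[C@@]2(C)CCCC(C)(C)[C@H]12 | intermediate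
30 | 6β-acetoxy-7β-TBSO-9α,13;15,16-diepoxylabd-14-ene | CC(=O)O[C@@H]1[C@H](O[Si](C)(C)C(C)(C)C)[C@@H](C)[C@]2(CC[C@]3(C=COC3)O2)[C@@]2(C)CCCC(C)(C)[C@H]12 | intermediate
31 | 6β-acetoxy-7β-hydroxy-9α,13;15,16-diepoxylabd-14-ene | CC(=O)O[C@@H]1[C@H](O)[C@@H](C)[C@]2(CC[C@]3(C=COC3)O2)[C@@]2(C)CCCC(C)(C)[C@H]12 | intermediate
32 | (13R)-6β-acetoxy-9α,13;15,16-diepoxylabd-14-en-7-one | CC(=O)O[C@@H]1C(=O)[C@@H](C)[C@]2(CC[C@]3(C=COC3)O2)[C@@]2(C)CCCC(C)(C)[C@H]12 | target

Total step count: 23
Longest linear sequence: 22 steps (steps 1–9 and 11–23)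

**Steps most likely to fail**

**Step 15 (key step).**
- Proton transfer to C8 instead of C11 would unmask an activated C7 carbonyl and open the reverse closure from C11 to C7.
- Crowding at C9 may slow C–C bond formation enough for ring C to open by loss of the C13–O bond.
- Facial selectivity at C9 may be poor.

The fallback sets out from 18 and comes back at 22. It makes the C8–C9 bond and the C9–O bond in separate, known operations. TESOTf and Et3N convert 18 into the triethylsilyl enol ether triethylsilyl ether F1. Ph3PAuCl/AgBF4 in CH2Cl2–MeOH closes ring B by 6-exo-dig carbocyclisation of the silyl enol ether onto the alkyne (Conia-ene type) to give the 9(11)-alkylidene ketone F2. TsOH·H2O in CH2Cl2 removes the silyl ether and moves the alkene into conjugation to give the 13-hydroxy-8-en-7-one F3. The C13 hydroxyl of F3 then adds to C9 by acid-catalysed 5-exo-trig oxa-Michael addition. Addition is axial, from the α face anti to the C10 methyl group, and C8 is protonated to the equatorial methyl epimer, which gives 22.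

**Step 16.**
- Enolisation may run toward C8.
- The silylated carbonyl may trigger ionisation of the β C9–O bond.
- The lactone may be silylated and lose the C13 oxygen.

The fallback sets out from 22 and comes back at 27. It exchanges the enolisable lactone for a base-stable mask so that kinetic deprotonation can be used.
- i-Bu2AlH reduces 22 to the 7-hydroxy lactol F4.
- MeOH with pyridinium p-toluenesulfonate caps the lactol as the methyl acetal F5.
- Dess–Martin oxidation restores the ketone in the keto acetal F6.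
- LiN(i-Pr)2 and then TBSOTf at −78 °C give the Δ6 silyl enol ether F7.
- Hydroboration–oxidation gives the 6α-alcohol F8.
- Dess–Martin oxidation gives the 6-ketone F9.
- NaBH4 attacks from the α face to give the 6β-alcohol F10.
- Aqueous AcOH–THF hydrolyses the acetal to lactol 27.

**Step 22.**
- The freed C7 oxygen, cis to the acetate, may take over the acetyl group.
- The allylic spiro ether of ring D may open with aromatisation to a furan during the last manipulations.

The fallback sets out from 27 and comes back at 32. It makes the enol ether in the last operation by a thermal, non-acidic elimination.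
- PhSH and BF3·OEt2 at −78 °C convert 27 into the C15 phenylthio acetal F11.
- Ac2O/DMAP gives the 6β-acetate F12.
- HF·pyridine removes the silyl group, in a medium that forms no alkoxide and so allows no acyl shift, to give the 7β-alcohol F13.
- Dess–Martin oxidation gives the 7-ketone F14.
- mCPBA at −78 °C gives the sulfoxide F15.
- Warming F15 in toluene with i-Pr2NEt and P(OMe)3 brings about syn elimination across C14–C15 to give 32.

**Further compounds**
F1 | step 15 | triethylsilyl enol ether triethylsilyl ether of 18 | C/C=C(\O[Si](CC)(CC)CC)C[C@H]1C(C)(C)CCC[C@]1(C)C#CC[C@@]2(O[Si](CC)(CC)CC)CC(=O)OC2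
F2 | step 15 | 9(11)-alkylidene 7-ketone with 13-OTES (C8 epimers) | CC1C(=O)C[C@H]2C(C)(C)CCC[C@]2(C)/C1=C/C[C@@]3(O[Si](CC)(CC)CC)CC(=O)OC3
F3 | step 15 | (13R)-13-hydroxy-7-oxolabd-8-en-15,16-olide | CC1=C(CC[C@@]3(O)CC(=O)OC3)[C@@]2(C)CCCC(C)(C)[C@@H]2CC1=O
F4 | step 16 | 7-hydroxy C15 lactol | C1C(O)[C@@H](C)[C@]2(CC[C@]3(CC(O)OC3)O2)[C@@]2(C)CCCC(C)(C)[C@H]12
F5 | step 16 | 7-hydroxy C15 methyl acetal | C1C(O)[C@@H](C)[C@]2(CC[C@]3(CC(OC)OC3)O2)[C@@]2(C)CCCC(C)(C)[C@H]12
F6 | step 16 | 7-oxo C15 methyl acetal | C1C(=O)[C@@H](C)[C@]2(CC[C@]3(CC(OC)OC3)O2)[C@@]2(C)CCCC(C)(C)[C@H]12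
F7 | step 16 | Δ6 TBS enol ether methyl acetal | C1=C(O[Si](C)(C)C(C)(C)C)[C@@H](C)[C@]2(CC[C@]3(CC(OC)OC3)O2)[C@@]2(C)CCCC(C)(C)[C@H]12
F8 | step 16 | 6α-hydroxy-7β-TBSO methyl acetal | O[C@H]1[C@H](O[Si](C)(C)C(C)(C)C)[C@@H](C)[C@]2(CC[C@]3(CC(OC)OC3)O2)[C@@]2(C)CCCC(C)(C)[C@H]12
F9 | step 16 | 6-oxo-7β-TBSO methyl acetal | O=C1[C@H](O[Si](C)(C)C(C)(C)C)[C@@H](C)[C@]2(CC[C@]3(CC(OC)OC3)O2)[C@@]2(C)CCCC(C)(C)[C@H]12
F10 | step 16 | 6β-hydroxy-7β-TBSO methyl acetal | O[C@@H]1[C@H](O[Si](C)(C)C(C)(C)C)[C@@H](C)[C@]2(CC[C@]3(CC(OC)OC3)O2)[C@@]2(C)CCCC(C)(C)[C@H]12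
F11 | step 22 | 6β-hydroxy-7β-TBSO C15 phenylthio acetal | O[C@@H]1[C@H](O[Si](C)(C)C(C)(C)C)[C@@H](C)[C@]2(CC[C@]3(CC(Sc4ccccc4)OC3)O2)[C@@]2(C)CCCC(C)(C)[C@H]12
F12 | step 22 | 6β-acetoxy-7β-TBSO C15 phenylthio acetal | CC(=O)O[C@@H]1[C@H](O[Si](C)(C)C(C)(C)C)[C@@H](C)[C@]2(CC[C@]3(CC(Sc4ccccc4)OC3)O2)[C@@]2(C)CCCC(C)(C)[C@H]12
F13 | step 22 | 6β-acetoxy-7β-hydroxy C15 phenylthio acetal | CC(=O)O[C@@H]1[C@H](O)[C@@H](C)[C@]2(CC[C@]3(CC(Sc4ccccc4)OC3)O2)[C@@]2(C)CCCC(C)(C)[C@H]12
F14 | step 22 | 6β-acetoxy-7-oxo C15 phenylthio acetal | CC(=O)O[C@@H]1C(=O)[C@@H](C)[C@]2(CC[C@]3(CC(Sc4ccccc4)OC3)O2)[C@@]2(C)CCCC(C)(C)[C@H]12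
F15 | step 22 | 6β-acetoxy-7-oxo C15 phenylsulfinyl acetal | CC(=O)O[C@@H]1C(=O)[C@@H](C)[C@]2(CC[C@]3(CC(S(=O)c4ccccc4)OC3)O2)[C@@]2(C)CCCC(C)(C)[C@H]12
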